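**Conventions.** Locants follow eremophilane numbering: C1 = CH–O, C4 = CH–CO2R (C15), C5 = quaternary C–CH3, C7 = CH bearing the C11–C13 unit, C8 = C=O, C9=C10. "α" is the face of the C5 methyl. Compounds 4–8 are racemic and drawn as the enantiomer carried forward.
**Assumption.** In step 10 the Taniaphos antipode is the one that delivers (S)-15 (sense of induction to be confirmed by rotation).

## Retrosynthetic overview
1. Integric acid ⇒ tert-butyl ester 21 ⇒ acid 18 + alcohol 12 (ester bond); the acrolein unit comes from a C7 allyl group (oxidative cleavage, then α-methylenation).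
2. γ-Hydroxy-enone 10 ⇒ ene-1,8-dione 8 (reduce both C=O, re-oxidise the unhindered C8 carbinol); a CBS reduction that is matched for only one enantiomer fixes absolute configuration (kinetic resolution).
3. Key disconnection C5–C6: ring A and the C5 quaternary centre arise from a 6-endo-trig radical cyclisation onto the fully substituted β-carbon of a C10-alkylated Hagemann-type enone (6), anti to the C4 ester.
4. Ring B, already carrying the C1 oxygen, C4 carboxyl and C5 methyl ⇒ tert-butyl acetoacetate + methyl vinyl ketone; C6–C9 ⇒ 1,4-dibromobutan-2-one.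
5. Ring order: B (condensation), then A (radical). Acid 18 comes from Cu-catalysed allylic alkylation and cross-metathesis.

## Route

**Step 1**
Reactants: 1, diketene
Product: 2, tert-butyl 3-oxobutanoate
Conditions: t-BuOH, NaOAc (cat.), 80 °C
Reagents that add atoms: tert-butanol, CC(C)(C)O
Why: Ring-opening acylation of the alcohol by diketene gives the acid-labile ester that is removed only in the last step.

**Step 2**
Reactants: 2, tert-butyl 3-oxobutanoate; 3, methyl vinyl ketone
Product: 4, (±)-tert-butyl 2-methyl-4-oxocyclohex-2-ene-1-carboxylate (tert-butyl Hagemann ester; ring B with C1=O, C4–CO2tBu, C5–CH3)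
Conditions: KOt-Bu (5 mol %), t-BuOH, 0 °C → rt; then pyrrolidine/AcOH (cat.), toluene, 80 °C, –H2O
Reagents that add atoms: none
Why: Michael addition then enamine aldol condensation (Robinson-type Hagemann ester synthesis); C4 is a labile vinylogous β-keto ester centre, so it is left racemic here.

**Step 3**
Reactants: 4, tert-butyl Hagemann ester; 5, 1,4-dibromobutan-2-one
Product: 6, (±)-tert-butyl 3-(4-bromo-2-oxobutyl)-2-methyl-4-oxocyclohex-2-ene-1-carboxylate (C10 now carries C9H2–C8(=O)–C7H2–C6H2Br)
Conditions: KOt-Bu (1.0 equiv), t-BuOH/THF, 0 °C; then 5 (1.1 equiv), 0 °C → rt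
Reagents that add atoms: none
Why: The extended enolate of Hagemann esters alkylates at the α-carbon (C10), and the α-bromoketone CH2Br reacts far faster than the primary CH2Br, so C9 is attached chemoselectively (dienolate SN2 alkylation).

**Step 4 (key step)**
Reactants: 6, bromo-ketone
Product: 7, (±)-tert-butyl 5-methyl-1,8-dioxodecalin-4-carboxylate, 5-CH3 cis to 4-CO2tBu, C10–H epimers (mainly cis-fused)
Conditions: Bu3SnH (1.3 equiv, syringe pump, 8 h), AIBN (0.2 equiv), PhH, 80 °C, 5 mM
Reagents that add atoms: none
Why: Radical conjugate addition. Bromine abstraction gives the primary C6 radical, which adds 6-endo-trig to C5, the enone β-carbon. 5-Exo attack at C10 is disfavoured by polarity, spiro strain and the sp2 C8 in the tether. Attack is anti to the pseudo-axial C4 ester (A1,2 strain with the C5 methyl), so the C5 quaternary centre forms with CH3 cis to CO2tBu; Sn–H then reduces the C10 α-keto radical. Neutral conditions leave the acidic C4–H untouched.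

**Step 5**
Reactants: 7, saturated 1,8-dione
Product: 8, (±)-tert-butyl 5-methyl-1,8-dioxo-Δ9(10)-octalin-4-carboxylate (ene-1,8-dione; (4S,5R) enantiomer drawn)
Conditions: IBX (2.5 equiv), DMSO/toluene, 70 °C
Reagents that add atoms: none
Why: IBX dehydrogenation of the 1,4-diketone across C9–C10 (each carbon is α to one carbonyl) gives the doubly conjugated ene-dione and erases the C10 centre.

**Step 6**
Reactants: 8, (±)-ene-1,8-dione
Product: 9, tert-butyl (1R,4S,5R)-1,8-dihydroxy-5-methyl-Δ9(10)-octalin-4-carboxylate (C8 epimers), single enantiomeric series, ≤50 %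
Conditions: (S)-2-methyl-CBS-oxazaborolidine (0.5 equiv), catecholborane (1.6 equiv), toluene, –78 → –40 °C; chromatography
Reagents that add atoms: none
Why: CBS reduction used as a kinetic resolution. With RL = C10 and RS = C2H2, the (S)-catalyst delivers hydride to the C1 face anti to the axial C5 methyl only in the (4S,5R) enantiomer, giving the 1α (axial, 1R) alcohol. In the other enantiomer that face is methyl-shielded, so only C8 is reduced and the resulting keto-alcohol is separated. The C8 configuration is irrelevant.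

**Step 7**
Reactants: 9, diol
Product: 10, tert-butyl (1R,4S,5R)-1-hydroxy-5-methyl-8-oxo-Δ9(10)-octalin-4-carboxylate
Conditions: MnO2 (20 equiv), CH2Cl2, rt
Reagents that add atoms: none
Why: Allylic oxidation selects the unhindered C8 carbinol; the C1–OH is axial, 1,3-diaxial to CH3 and next to the tetrasubstituted C10 (as in steroidal 4-ene-3,6-diols giving 6-hydroxy-4-en-3-ones).

**Step 8**
Reactants: 10, hydroxy-enone; 11, allyl bromide
Product: 12, tert-butyl (1R,4S,5R,7R)-1-hydroxy-5-methyl-8-oxo-7-(prop-2-enyl)-Δ9(10)-octalin-4-carboxylate (7β-allyl, trans to 5-CH3)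
Conditions: LDA (2.2 equiv), THF, –78 °C; allyl bromide (1.2 equiv), –78 → –20 °C
Reagents that add atoms: none
Why: Kinetic α′-deprotonation gives the cross-conjugated C7 enolate (the C1 alkoxide protects the OH); alkylation occurs anti to the axial C5 methyl, giving the equatorial, also thermodynamic, 7β isomer.

**Step 9**
Reactants: 13, (E)-hept-2-en-1-ol
Product: 14, (E)-1-bromohept-2-ene
Conditions: PBr3 (0.4 equiv), Et2O, 0 °C
Reagents that add atoms: phosphorus tribromide, BrP(Br)Br
Why: SN2 bromination of the primary allylic alcohol with retention of E geometry.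

**Step 10**
Reactants: 14, (E)-1-bromohept-2-ene
Product: 15, (S)-3-methylhept-1-ene
Conditions: MeMgBr (1.2 equiv), CuBr·SMe2 (1 mol %), Taniaphos (1.2 mol %), CH2Cl2, –75 °C
Reagents that add atoms: methylmagnesium bromide, C[Mg]Br
Why: Cu-catalysed asymmetric allylic alkylation (SN2′, branched-selective); the ligand sets the side-chain stereocentre.

**Step 11**
Reactants: 15, (S)-3-methylhept-1-ene; 16, methacrolein
Product: 17, (2E,4S)-2,4-dimethyloct-2-enal
Conditions: Hoveyda–Grubbs II (5 mol %), methacrolein (8 equiv), CH2Cl2, 40 °C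
Reagents that add atoms: none
Why: Olefin cross-metathesis gives the E trisubstituted enal (thermodynamic); no base, so the allylic stereocentre is untouched.

**Step 12**
Reactants: 17, enal
Product: 18, (2E,4S)-2,4-dimethyloct-2-enoic acid
Conditions: NaClO2, NaH2PO4, 2-methyl-2-butene, t-BuOH/H2O, 0 °C → rt
Reagents that add atoms: sodium chlorite, [Na+].[O-]Cl=O
Why: Pinnick oxidation of the enal without touching the alkene or the stereocentre.

**Step 13**
Reactants: 12, alcohol; 18, acid
Product: 19, tert-butyl (1R,4S,5R,7R)-1-[(2E,4S)-2,4-dimethyloct-2-enoyloxy]-5-methyl-8-oxo-7-(prop-2-enyl)-Δ9(10)-octalin-4-carboxylate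
Conditions: 18, 2,4,6-trichlorobenzoyl chloride, Et3N, THF, rt; then 12, DMAP, toluene, 50 °C
Reagents that add atoms: none
Why: Yamaguchi esterification acylates the hindered axial C1–OH; no stereocentre is altered.

**Step 14**
Reactants: 19, allyl ester
Product: 20, the corresponding 7-(2-oxoethyl) compound (7S by CIP, same 7β geometry)
Conditions: OsO4 (2 mol %), NaIO4 (4 equiv), 2,6-lutidine, dioxane/H2O, rt
Reagents that add atoms: osmium tetroxide, O=[Os](=O)(=O)=O, with sodium periodate, [Na+].[O-]I(=O)(=O)=O
Why: Lemieux–Johnson cleavage selects the electron-rich terminal alkene over the two electron-poor trisubstituted C=C bonds.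

**Step 15**
Reactants: 20, aldehyde
Product: 21, integric acid tert-butyl ester (7-(3-oxoprop-1-en-2-yl))
Conditions: Eschenmoser's salt (3 equiv), Et3N, CH2Cl2, rt
Reagents that add atoms: N,N-dimethylmethyleneiminium iodide, C=[N+](C)C.[I-]
Why: Mannich reaction then amine elimination (α-methylenation of the aldehyde) builds the 2-substituted acrolein; C7 stays in, or equilibrates to, the equatorial 7β configuration.

**Step 16**
Reactants: 21, tert-butyl ester
Product: 22, integric acid
Conditions: TFA/CH2Cl2 (1:4), 0 °C → rt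
Reagents that add atoms: none
Why: Acidolysis of the tert-butyl ester; the enal, enone and allylic enoate (allylic to an electron-poor alkene) tolerate TFA.

## Compound list
1 | diketene | C=C1CC(=O)O1 | starting material
2 | tert-butyl 3-oxobutanoate | CC(=O)CC(=O)OC(C)(C)C | intermediate
3 | methyl vinyl ketone | CC(=O)C=C | starting material
4 | (±)-tert-butyl 2-methyl-4-oxocyclohex-2-ene-1-carboxylate | CC1=CC(=O)CCC1C(=O)OC(C)(C)C | intermediate
5 | 1,4-dibromobutan-2-one | BrCC(=O)CCBr | starting material
6 | (±)-tert-butyl 3-(4-bromo-2-oxobutyl)-2-methyl-4-oxocyclohex-2-ene-1-carboxylate | CC1=C(CC(=O)CCBr)C(=O)CCC1C(=O)OC(C)(C)C | intermediate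
7 | (±)-tert-butyl 5-methyl-1,8-dioxodecalin-4-carboxylate, CH3 cis to CO2tBu, C10 epimers | C1C[C@@]2(C)C(CC1=O)C(=O)CC[C@@H]2C(=O)OC(C)(C)C | intermediate
8 | (±)-tert-butyl 5-methyl-1,8-dioxo-Δ9(10)-octalin-4-carboxylate ((4S,5R) drawn) | C1C[C@@]2(C)C(=CC1=O)C(=O)CC[C@@H]2C(=O)OC(C)(C)C | intermediate
9 | tert-butyl (1R,4S,5R)-1,8-dihydroxy-5-methyl-Δ9(10)-octalin-4-carboxylate (C8 epimers) | C1C[C@@]2(C)C(=CC1O)[C@H](O)CC[C@@H]2C(=O)OC(C)(C)C | intermediate
10 | tert-butyl (1R,4S,5R)-1-hydroxy-5-methyl-8-oxo-Δ9(10)-octalin-4-carboxylate | C1C[C@@]2(C)C(=CC1=O)[C@H](O)CC[C@@H]2C(=O)OC(C)(C)C | intermediate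
11 | allyl bromide | C=CCBr | starting material
12 | 7β-allyl derivative of 10 (1R,4S,5R,7R) | C=CC[C@@H]1C[C@@]2(C)C(=CC1=O)[C@H](O)CC[C@@H]2C(=O)OC(C)(C)C | intermediate
13 | (E)-hept-2-en-1-ol | CCCC/C=C/CO | starting material
14 | (E)-1-bromohept-2-ene | CCCC/C=C/CBr | intermediate
15 | (S)-3-methylhept-1-ene | C=C[C@@H](C)CCCC | intermediate
16 | methacrolein | CC(=C)C=O | starting material
17 | (2E,4S)-2,4-dimethyloct-2-enal | O=C/C(C)=C/[C@@H](C)CCCC | intermediate
18 | (2E,4S)-2,4-dimethyloct-2-enoic acid | OC(=O)/C(C)=C/[C@@H](C)CCCC | intermediate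
19 | C1 ester of 12 with 18 | C=CC[C@@H]1C[C@@]2(C)C(=CC1=O)[C@H](OC(=O)/C(C)=C/[C@@H](C)CCCC)CC[C@@H]2C(=O)OC(C)(C)C | intermediate
20 | 7-(2-oxoethyl) aldehyde | O=CC[C@@H]1C[C@@]2(C)C(=CC1=O)[C@H](OC(=O)/C(C)=C/[C@@H](C)CCCC)CC[C@@H]2C(=O)OC(C)(C)C | intermediate
21 | integric acid tert-butyl ester | C=C(C=O)[C@@H]1C[C@@]2(C)C(=CC1=O)[C@H](OC(=O)/C(C)=C/[C@@H](C)CCCC)CC[C@@H]2C(=O)OC(C)(C)C | intermediate
22 | integric acid | C=C(C=O)[C@@H]1C[C@@]2(C)C(=CC1=O)[C@H](OC(=O)/C(C)=C/[C@@H](C)CCCC)CC[C@@H]2C(=O)O | target

## Summary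
Total steps: 16. Longest linear sequence: 12 (steps 1–8, then 13–16); the side-chain branch is 4 steps (9–12).

Steps most likely to fail:
- **Step 4 (6-endo radical cyclisation onto the hindered β-carbon; risks are simple reduction or 5-exo spirocyclisation).** Fallback: dehydrobrominate 6 to the vinyl ketone and forge the same C5–C6 bond by reductive enone–enone radical coupling (SmI2/HMPA/t-BuOH, or Ru(bpy)3Cl2, i-Pr2NEt, HCO2H, visible light), where the β-radical comes from enone reduction instead of halide abstraction.
- **Step 6 (CBS kinetic resolution; risks are insufficient matched/mismatched discrimination or 1,4-reduction).**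
- **Step 13 (acylation of the hindered axial C1–OH with an α-branched enoic acid).** Fallback: acylate 12 with 2-(diethoxyphosphoryl)propanoic acid (DCC/DMAP) and build the enoate on the core by Horner–Wadsworth–Emmons reaction with (S)-2-methylhexanal (from ozonolysis of 15).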